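In ent-kaurane numbering the target is ring A joined by the C9–C10 bond to a bicyclo[3.2.1]octane (rings C and D). The plan rests on the three-carbon bridge C9–C11–C12 of ring C. This bridge spans C8 and C13, the two ring D carbons flanking C14. A rhodium vinylcarbenoid cyclopropanates the C13=C16 enol ether bond of a flat, achiral 2-siloxycyclopentadiene. Strain-driven Cope rearrangement of the cis-divinylcyclopropane then forges C8–C9. One operation closes ring C, sets C8 and C13, and leaves C12 and C16 differentiated. The derived C9=C11–C12 enone then captures the C10 tertiary radical of a separately built ring A.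

Key step: step 9

Atom labels (ent-kaurane numbering):
- Ring A is C1–C5 and C10.
- C19 and C6 are the carboxyl carbons on C4 and C5.
- C18 and C20 are the methyl groups on C4 and C10.
- C7 is the aldehyde carbon on C8, and C17 is the methylidene carbon on C16.

Assumption: the facial sense of the two chiral catalysts (steps 1 and 9) is taken as drawn. Both catalysts are available in either mirror-image form, so the antipode is used if the sense proves opposite.

Step 1
Reactants: 1 di-tert-butyl fumarate; 2 (E)-penta-1,3-diene
Product: 3 di-tert-butyl (1S,2S)-3-methylcyclohex-4-ene-1,2-dicarboxylate (both C3 epimers)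
Conditions: (S)-3,3-diphenyl-1-(o-tolyl)tetrahydro-1H,3H-pyrrolo[1,2-c][1,3,2]oxazaborole (20 mol %), Tf2NH (20 mol %), 2 (3 equiv), CH2Cl2, −20 °C
Reagents that add atoms: none
Why: Enantioselective Diels–Alder reaction closing ring A: the cationic oxazaborolidinium Lewis acid binds one fumarate carbonyl and shields one alkene face, so the suprafacial addition should fix the trans (1S,2S) pair, of which C5 is carried to the target, while the methyl-bearing C10 forms as an epimer mixture that is erased in step 3.

Step 2
Reactants: 3 di-tert-butyl (1S,2S)-3-methylcyclohex-4-ene-1,2-dicarboxylate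
Product: 5 di-tert-butyl (1R,2S)-1,3-dimethylcyclohex-4-ene-1,2-dicarboxylate, via lithium enolate 4 (not isolated)
Conditions: LDA (1.1 equiv), THF, −78 °C; MeI, DMPU, −78 → −20 °C
Reagents that add atoms: iodomethane, CI
Why: Ester enolate alkylation: LDA should remove the less hindered α-proton at C4 (remote from the ring methyl), and because allylic strain against the exocyclic enolate forces the neighbouring C5 ester pseudoaxial, MeI enters anti to it, which makes the two esters cis and sets the quaternary C4.

Step 3
Reactants: 5 di-tert-butyl (1R,2S)-1,3-dimethylcyclohex-4-ene-1,2-dicarboxylate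
Product: 6 di-tert-butyl (1R,2S)-1,3-dimethylcyclohex-3-ene-1,2-dicarboxylate
Conditions: RuHCl(CO)(PPh3)3 (5 mol %), toluene, 110 °C
Reagents that add atoms: none
Why: Alkene isomerisation by ruthenium hydride insertion and β-hydride elimination should move the disubstituted C1=C2 bond to the more stable trisubstituted C10=C1 position, a further shift into conjugation needing an unfavourable tertiary ruthenium alkyl; no stereocentre is made and both C10 epimers converge on 6.

Step 4
Reactants: 7 2,2-dimethoxyacetaldehyde; 8 but-3-en-2-one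
Product: 9 1,1-dimethoxyhexane-2,5-dione
Conditions: 3-benzyl-5-(2-hydroxyethyl)-4-methylthiazolium chloride (10 mol %), Et3N (30 mol %), EtOH, 78 °C
Reagents that add atoms: none
Why: Stetter reaction: the thiazolylidene turns the aldehyde carbon into an acyl anion equivalent that adds 1,4 to the enone and gives the 1,4-diketone; no stereocentre is formed.

Step 5
Reactants: 9 1,1-dimethoxyhexane-2,5-dione
Product: 10 3-(dimethoxymethyl)cyclopent-2-en-1-one
Conditions: 2% aq NaOH, EtOH, reflux
Reagents that add atoms: none
Why: Intramolecular aldol condensation (5-enolexo): the methyl ketone enolate attacks the more electrophilic acetal-flanked ketone and dehydration gives ring D as the cyclopentenone, the acetal being inert to base.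

Step 6
Reactants: 10 3-(dimethoxymethyl)cyclopent-2-en-1-one
Product: 12 [4-(dimethoxymethyl)cyclopenta-1,3-dien-2-yl]oxy(triethyl)silane, via lithium dienolate 11 (not isolated)
Conditions: LDA (1.05 equiv), THF, −78 °C; Et3SiCl, −78 °C; cold pentane work-up, used at once
Reagents that add atoms: chlorotriethylsilane, CC[Si](Cl)(CC)CC
Why: Kinetic α′-deprotonation at C13 and O-silylation give the cross-conjugated 2-siloxycyclopentadiene with C14 as the only sp3 ring carbon, and the low temperature suppresses 1,5-hydrogen shifts.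

Step 7
Reactants: 13 ethyl 2-diazo-3-oxobutanoate
Product: 14 ethyl 2-diazo-3-hydroxybutanoate (racemic)
Conditions: NaBH4, MeOH, 0 °C
Reagents that add atoms: none
Why: Chemoselective borohydride reduction of the ketone leaves the acceptor-stabilised diazo ester untouched, and the new carbinol centre is lost in step 8.

Step 8
Reactants: 14 ethyl 2-diazo-3-hydroxybutanoate
Product: 15 ethyl 2-diazobut-3-enoate
Conditions: POCl3, Et3N, CH2Cl2, 0 °C → 23 °C; kept cold and used at once
Reagents that add atoms: none
Why: Activation of the alcohol as a dichlorophosphate and amine-induced β-elimination is the standard dehydration route to vinyldiazoacetates.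

Step 9
Reactants: 12 [4-(dimethoxymethyl)cyclopenta-1,3-dien-2-yl]oxy(triethyl)silane; 15 ethyl 2-diazobut-3-enoate
Product: 17 ethyl (1S,5R)-5-(dimethoxymethyl)-7-[(triethylsilyl)oxy]bicyclo[3.2.1]octa-2,6-diene-2-carboxylate, via divinylcyclopropane 16 (not isolated)
Conditions: Rh2(R-DOSP)4 (1 mol %), 12 (2 equiv), hexanes, −40 °C, slow addition of 15, then warm to 23 °C
Reagents that add atoms: none
Why: Rh2(R-DOSP)4 expels N2 from 15 and the donor/acceptor vinylcarbenoid adds end-on to the most electron-rich and least hindered π bond of 12, the C13=C16 silyl enol ether, to give the donor–acceptor cis-divinylcyclopropane 16 with the vinyl group endo, which relieves its ring strain by a boat-shaped [3,3] shift that breaks C12–C16 and makes C8–C9. The closest known reaction type is the tandem cyclopropanation/Cope rearrangement (formal [4+3] cycloaddition) of vinyldiazoacetates with cyclopentadiene and with siloxydienes. Ring C is closed as a [4+3] annulation across C13 and C8 of ring D, C12–C13 in the cyclopropanation and C8–C9 in the sigmatropic step, and because C14 already ties C8 to C13 the new seven-membered perimeter contains the six-membered ring C8–C14–C13–C12–C11–C9. C13 is set by the chiral carboxylate pocket of the catalyst, which selects one enantiotopic face of the planar diene, and C8 follows by necessity because the bridge can span only one face of ring D. The step needs selectivity for C13=C16 over C15=C8, attack at the carbenoid carbon rather than at the vinyl terminus, and no 1,5-hydrogen shift in 12; these are secured by the siloxy donor set against the inductively deactivated acetal-bearing alkene, by the hydrocarbon solvent, and by holding the mixture at −40 °C until 15 is consumed.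

Step 10
Reactants: 17 ethyl (1S,5R)-5-(dimethoxymethyl)-7-[(triethylsilyl)oxy]bicyclo[3.2.1]octa-2,6-diene-2-carboxylate
Product: 18 (1S,5R)-5-(dimethoxymethyl)-7-oxobicyclo[3.2.1]oct-2-ene-2-carboxylic acid
Conditions: LiOH·H2O (3 equiv), THF/MeOH/H2O, 0 → 23 °C; then 0.5 M HCl to pH 4, 0 °C
Reagents that add atoms: lithium hydroxide, [Li+].[OH-]
Why: Saponification of the unhindered enoate, with hydroxide also cleaving the triethylsilyl enol ether to the C16 ketone; C13 is a bridgehead and cannot enolise, and the acetal is stable to base and to the brief mild acidification.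

Step 11
Reactants: 18 (1S,5R)-5-(dimethoxymethyl)-7-oxobicyclo[3.2.1]oct-2-ene-2-carboxylic acid
Product: 21 (1S,5R)-5-(dimethoxymethyl)bicyclo[3.2.1]octane-2,7-dione, via acyl azide 19 (not isolated), via vinyl isocyanate 20 (not isolated)
Conditions: (PhO)2P(O)N3 (1.1 equiv), Et3N (1.2 equiv), toluene, 0 → 85 °C; then THF/aq NaH2PO4 (pH 4.5), 45 °C
Reagents that add atoms: diphenylphosphoryl azide, O=P(N=[N+]=[N-])(Oc1ccccc1)Oc1ccccc1; water, O
Why: Curtius rearrangement of the α,β-unsaturated acid moves C12 from carbon to nitrogen, and buffered hydrolysis of the vinyl isocyanate (carbamic acid, enamine, imine) leaves the C12 ketone one carbon shorter at a pH the acetal should survive; no stereocentre is touched.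

Step 12
Reactants: 21 (1S,5R)-5-(dimethoxymethyl)bicyclo[3.2.1]octane-2,7-dione
Product: 22 (1R,5R)-5-(dimethoxymethyl)bicyclo[3.2.1]oct-3-ene-2,7-dione
Conditions: IBX (2 equiv), DMSO, 70 °C
Reagents that add atoms: none
Why: IBX dehydrogenation of a ketone is regiospecific here, because only C11–C9 offers an enolisable α-hydrogen with a β-hydrogen, C13 being a bridgehead and C8 quaternary.

Step 13
Reactants: 22 (1R,5R)-5-(dimethoxymethyl)bicyclo[3.2.1]oct-3-ene-2,7-dione; 6 di-tert-butyl (1R,2S)-1,3-dimethylcyclohex-3-ene-1,2-dicarboxylate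
Product: 23 di-tert-butyl (1R,2S,3S)-3-[(1R,2S,5S)-1-(dimethoxymethyl)-4,6-dioxobicyclo[3.2.1]octan-2-yl]-1,3-dimethylcyclohexane-1,2-dicarboxylate
Conditions: Fe(acac)3 (30 mol %), PhSiH3 (2.5 equiv), 6 (3 equiv), EtOH/(CH2OH)2 5:1, 60 °C
Reagents that add atoms: none
Why: Hydrogen-atom-transfer Giese coupling (reductive olefin coupling): an iron hydride delivers H to C1 of 6, the nucleophilic tertiary C10 radical bonds through its face anti to the two cis esters (sets C10) to the β-carbon C9 of 22 from the exo face, syn to the one-carbon bridge C14 and away from the C15–C16 bridge (sets C9 with ring A axial on ring C), and ethanol protonates the resulting enolate.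

Step 14
Reactants: 23 di-tert-butyl (1R,2S,3S)-3-[(1R,2S,5S)-1-(dimethoxymethyl)-4,6-dioxobicyclo[3.2.1]octan-2-yl]-1,3-dimethylcyclohexane-1,2-dicarboxylate
Product: 24 di-tert-butyl (1R,2S,3S)-3-[(1R,2S,5R)-1-(dimethoxymethyl)-6-methylidene-4-oxobicyclo[3.2.1]octan-2-yl]-1,3-dimethylcyclohexane-1,2-dicarboxylate
Conditions: Ph3PCH3Br (1.3 equiv), KOtBu (1.2 equiv), THF, 0 °C; then 23, −20 → 0 °C
Reagents that add atoms: methyltriphenylphosphonium bromide, C[P+](c1ccccc1)(c1ccccc1)c1ccccc1.[Br-]
Why: Wittig methylenation: the C16 cyclopentanone has an open exo face, whereas C12 is screened on one face by the axial ring A substituent at C9 and on the other by the C15–C16 bridge, so a small excess of ylide should take C16 only; no stereocentre changes.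

Step 15
Reactants: 24 di-tert-butyl (1R,2S,3S)-3-[(1R,2S,5R)-1-(dimethoxymethyl)-6-methylidene-4-oxobicyclo[3.2.1]octan-2-yl]-1,3-dimethylcyclohexane-1,2-dicarboxylate
Product: 25 (1R,2S,3S)-3-[(1R,2S,5R)-1-formyl-6-methylidene-4-oxobicyclo[3.2.1]octan-2-yl]-1,3-dimethylcyclohexane-1,2-dicarboxylic acid (target)
Conditions: TFA/CH2Cl2 1:4, H2O (10 equiv), 0 → 23 °C
Reagents that add atoms: water, O
Why: Acidolysis: TFA cleaves both tert-butyl esters by alkyl–oxygen fission, which is indifferent to the crowding at C4 and C5, and the water hydrolyses the dimethyl acetal to the C7 aldehyde; C8 is quaternary and C13 a bridgehead, so nothing can epimerise or move into conjugation.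

Compound list
1 | di-tert-butyl fumarate | CC(C)(C)OC(=O)/C=C/C(=O)OC(C)(C)C | starting material
2 | (E)-penta-1,3-diene | C/C=C/C=C | starting material
3 | di-tert-butyl (1S,2S)-3-methylcyclohex-4-ene-1,2-dicarboxylate, both C3 epimers | CC1C=CC[C@H](C(=O)OC(C)(C)C)[C@H]1C(=O)OC(C)(C)C | intermediate
4 | lithium enolate of 3 at C4 | CC1C=CCC(=C([O-])OC(C)(C)C)[C@H]1C(=O)OC(C)(C)C.[Li+] | intermediate
5 | di-tert-butyl (1R,2S)-1,3-dimethylcyclohex-4-ene-1,2-dicarboxylate, esters cis, both C3 epimers | CC1C=CC[C@@](C)(C(=O)OC(C)(C)C)[C@H]1C(=O)OC(C)(C)C | intermediate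
6 | di-tert-butyl (1R,2S)-1,3-dimethylcyclohex-3-ene-1,2-dicarboxylate | CC1=CCC[C@@](C)(C(=O)OC(C)(C)C)[C@H]1C(=O)OC(C)(C)C | intermediate
7 | 2,2-dimethoxyacetaldehyde | COC(OC)C=O | starting material
8 | but-3-en-2-one | CC(=O)C=C | starting material
9 | 1,1-dimethoxyhexane-2,5-dione | COC(OC)C(=O)CCC(C)=O | intermediate
10 | 3-(dimethoxymethyl)cyclopent-2-en-1-one | COC(OC)C1=CC(=O)CC1 | intermediate
11 | lithium cross-conjugated dienolate of 10 | COC(OC)C1=CC([O-])=CC1.[Li+] | intermediate
12 | [4-(dimethoxymethyl)cyclopenta-1,3-dien-2-yl]oxy(triethyl)silane | COC(OC)C1=CC(O[Si](CC)(CC)CC)=CC1 | intermediate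
13 | ethyl 2-diazo-3-oxobutanoate | CCOC(=O)C(=[N+]=[N-])C(C)=O | starting material
14 | ethyl 2-diazo-3-hydroxybutanoate (racemic) | CCOC(=O)C(=[N+]=[N-])C(C)O | intermediate
15 | ethyl 2-diazobut-3-enoate | CCOC(=O)C(=[N+]=[N-])C=C | intermediate
16 | ethyl 3-(dimethoxymethyl)-6-ethenyl-1-[(triethylsilyl)oxy]bicyclo[3.1.0]hex-2-ene-6-carboxylate, ethenyl endo (cis to the five-membered ring) | CC[Si](CC)(CC)O[C@]12C=C(C(OC)OC)C[C@H]1[C@@]2(C(=O)OCC)C=C | intermediate
17 | ethyl (1S,5R)-5-(dimethoxymethyl)-7-[(triethylsilyl)oxy]bicyclo[3.2.1]octa-2,6-diene-2-carboxylate | CC[Si](CC)(CC)OC1=C[C@]2(C(OC)OC)C[C@H]1C(C(=O)OCC)=CC2 | intermediate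
18 | (1S,5R)-5-(dimethoxymethyl)-7-oxobicyclo[3.2.1]oct-2-ene-2-carboxylic acid | O=C1C[C@]2(C(OC)OC)C[C@H]1C(C(=O)O)=CC2 | intermediate
19 | acyl azide of 18 | O=C1C[C@]2(C(OC)OC)C[C@H]1C(C(=O)N=[N+]=[N-])=CC2 | intermediate
20 | 5-(dimethoxymethyl)-2-isocyanatobicyclo[3.2.1]oct-2-en-7-one, bridgeheads as in 18 | O=C1C[C@]2(C(OC)OC)C[C@H]1C(N=C=O)=CC2 | intermediate
21 | (1S,5R)-5-(dimethoxymethyl)bicyclo[3.2.1]octane-2,7-dione | O=C1C[C@]2(C(OC)OC)C[C@H]1C(=O)CC2 | intermediate
22 | (1R,5R)-5-(dimethoxymethyl)bicyclo[3.2.1]oct-3-ene-2,7-dione | O=C1C[C@]2(C(OC)OC)C[C@H]1C(=O)C=C2 | intermediate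
23 | di-tert-butyl (1R,2S,3S)-3-[(1R,2S,5S)-1-(dimethoxymethyl)-4,6-dioxobicyclo[3.2.1]octan-2-yl]-1,3-dimethylcyclohexane-1,2-dicarboxylate | O=C1C[C@]2(C(OC)OC)C[C@H]1C(=O)C[C@H]2[C@]1(C)CCC[C@@](C)(C(=O)OC(C)(C)C)[C@H]1C(=O)OC(C)(C)C | intermediate
24 | di-tert-butyl (1R,2S,3S)-3-[(1R,2S,5R)-1-(dimethoxymethyl)-6-methylidene-4-oxobicyclo[3.2.1]octan-2-yl]-1,3-dimethylcyclohexane-1,2-dicarboxylate | C=C1C[C@]2(C(OC)OC)C[C@H]1C(=O)C[C@H]2[C@]1(C)CCC[C@@](C)(C(=O)OC(C)(C)C)[C@H]1C(=O)OC(C)(C)C | intermediate
25 | (1R,2S,3S)-3-[(1R,2S,5R)-1-formyl-6-methylidene-4-oxobicyclo[3.2.1]octan-2-yl]-1,3-dimethylcyclohexane-1,2-dicarboxylic acid | C=C1C[C@]2(C(=O))C[C@H]1C(=O)C[C@H]2[C@]1(C)CCC[C@@](C)(C(=O)O)[C@H]1C(=O)O | target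

Total step count: 15. Longest linear sequence: 10 steps (7 and 8 to 25 through steps 4, 5, 6, 9, 10, 11, 12, 13, 14, 15).

Steps most likely to fail

Step 13.
- What may go wrong: the crowded tertiary radical may be quenched before it can bond to the hindered C9. It may instead hand a hydrogen back to iron, which would isomerise 6 into the unreactive conjugated ester. The iron hydride may also simply reduce the enone of 22.
- Fallback: it sets out from 6 and makes the same radical irreversibly, without any metal hydride. Mukaiyama hydration (Mn(dpm)3, PhSiH3, O2, iPrOH) should give the tertiary alcohol di-tert-butyl 3-hydroxy-1,3-dimethylcyclohexane-1,2-dicarboxylate F1. Acylation with methyl chlorooxoacetate (DMAP, Et3N) gives the methyl oxalate F2, and CsOH in aqueous THF gives the cesium oxalate F3. Visible-light photoredox fragmentation of F3 (Ir[dF(CF3)ppy]2(dtbbpy)PF6, blue light, DME/DMF, H2O) in the presence of 22 loses two molecules of CO2. The C10 radical then adds to C9, and the route is rejoined at 23.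

Step 9.
- What may go wrong: the siloxycyclopentadiene may scramble by 1,5-hydrogen shift before it is trapped. The enol ether may attack the unsubstituted vinyl terminus of the carbenoid, which would give open-chain alkylation. The donor–acceptor cyclopropane may open to a zwitterion instead of rearranging.
- Fallback: it sets out from the lithium dienolate 11, so that no neutral cyclopentadiene is ever present. It closes ring C by the Brook-rearrangement-mediated [3+4] annulation. Addition of 11 to (E)-3-(phenylthio)-1-(tert-butyldimethylsilyl)prop-2-en-1-one (THF, −80 → −30 °C) is followed by 1,2-Brook shift, cyclopropanolate formation and anionic oxy-Cope rearrangement. This should give the bicyclic silyl enol ether sulfide F4. TBAF then liberates the C12 enolate, which ejects thiophenolate (E1cB), and the route is rejoined at 22 as the racemate. The antipodes are parted after step 13, where the single enantiomer 6 turns them into separable diastereomers.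

Step 14.
- What may go wrong: the ylide may discriminate poorly between the two ketones. As a nucleophile it may also cleave the non-enolisable 1,3-diketone C12–C13–C16.
- Fallback: it sets out from 18 and installs C17 while C16 is the only ketone. Excess Ph3P=CH2 on the keto acid gives the methylidene acid F5. Curtius degradation as in step 11, through the acyl azide F6 and the vinyl isocyanate F7, gives the methylidene ketone F8. IBX then gives the methylidene enone F9. The exocyclic alkene of F9 would itself accept hydrogen from an iron hydride, so the union with ring A is made with the cesium oxalate F3 under the photoredox conditions described for step 13. The route is rejoined at 24.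

Further compounds
F1 | step 13 | di-tert-butyl (1R,2R)-3-hydroxy-1,3-dimethylcyclohexane-1,2-dicarboxylate, hydroxyl anti to the esters | O[C@]1(C)CCC[C@@](C)(C(=O)OC(C)(C)C)[C@H]1C(=O)OC(C)(C)C
F2 | step 13 | methyl oxalate of F1 | COC(=O)C(=O)O[C@]1(C)CCC[C@@](C)(C(=O)OC(C)(C)C)[C@H]1C(=O)OC(C)(C)C
F3 | step 13 | cesium oxalate of F1 | [Cs+].[O-]C(=O)C(=O)O[C@]1(C)CCC[C@@](C)(C(=O)OC(C)(C)C)[C@H]1C(=O)OC(C)(C)C
F4 | step 9 | 2-[(tert-butyldimethylsilyl)oxy]-5-(dimethoxymethyl)-4-(phenylthio)bicyclo[3.2.1]oct-2-en-7-one (racemic) | CC(C)(C)[Si](C)(C)OC1=CC(Sc2ccccc2)C2(C(OC)OC)CC(=O)C1C2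
F5 | step 14 | 5-(dimethoxymethyl)-7-methylidenebicyclo[3.2.1]oct-2-ene-2-carboxylic acid, bridgeheads as in 18 | C=C1C[C@]2(C(OC)OC)C[C@H]1C(C(=O)O)=CC2
F6 | step 14 | acyl azide of F5 | C=C1C[C@]2(C(OC)OC)C[C@H]1C(C(=O)N=[N+]=[N-])=CC2
F7 | step 14 | 5-(dimethoxymethyl)-2-isocyanato-7-methylidenebicyclo[3.2.1]oct-2-ene | C=C1C[C@]2(C(OC)OC)C[C@H]1C(N=C=O)=CC2
F8 | step 14 | 5-(dimethoxymethyl)-7-methylidenebicyclo[3.2.1]octan-2-one | C=C1C[C@]2(C(OC)OC)C[C@H]1C(=O)CC2
F9 | step 14 | 5-(dimethoxymethyl)-7-methylidenebicyclo[3.2.1]oct-3-en-2-one | C=C1C[C@]2(C(OC)OC)C[C@H]1C(=O)C=C2
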